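**Plan**

Numbering: fragment B is the trione half (C1 and C2 adjacent ketones, C3 the quaternary carbon with ethyl and the ether oxygen, C4 ketone, arene C4a–C8a). Fragment A is the naphthazarin half (C2 ethyl, C3 ether oxygen).
Cuts, in retrosynthetic order: the six O–CH3 bonds and the fragment A quinone (back to a pentamethoxynaphthyl ether); the two C=O groups at C1/C2 (back to a cis C1=C2 alkene); C1=C2 itself (metathesis); C4–C4a (aryllithium plus aldehyde); C3–O (allylic etherification of a fragment A naphthol).
Enabling feature: in the carbocycle C1–C2–C3–C4–C4a–C8a, the neighbouring carbonyl carbons C1 (on arene carbon C8a) and C2 (on C3) are an alkene in a higher oxidation state. One vinyl group on C3 and one on C8a of the C4 aryl ketone therefore carry every carbon needed to close this ring.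
Forward: the second ring of the fragment A naphthalene is built first, by ring expansion of an aryl cyclobutenone made from a squarate. The C3–C4 unit is then attached to its oxygen, the fragment B arene is added at C4, the fragment B carbocycle closes by metathesis, and oxidation and demethylation finish the molecule.
Stereochemistry: C3 is the only stereocentre. It is set when the naphthol opens racemic 2-ethyl-2-vinyloxirane in a palladium-catalysed dynamic kinetic asymmetric reaction under a chiral diphosphine. It is quaternary and cannot epimerise; its descriptor changes from R to S at the trione stage only because the CIP priorities change.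

Key step: step 15

Assumption on the chemistry: the (S,S) ligand is written in step 6. Which antipode of the ligand gives the R ether with this nucleophile must be confirmed on the first sample, and the (R,R) ligand replaces it if needed.
Remark: fragment A of the target is a naphthazarin. Its two quinoid tautomers interconvert by proton transfer, and the target SMILES is one drawing of that pair.
Abbreviation: ArA = 3-ethyl-1,4,5,7,8-pentamethoxynaphthalen-2-yl (fragment A as its pentamethyl ether).

**Route**

Step 1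
Reactants: 1 1-bromo-2,4,5-trimethoxybenzene; 2 diisopropyl squarate (3,4-di(propan-2-yloxy)cyclobut-3-ene-1,2-dione)
Product: 5 4-methoxy-2,3-di(propan-2-yloxy)-4-(2,4,5-trimethoxyphenyl)cyclobut-2-en-1-one (racemic), via 2,4,5-trimethoxyphenyllithium 3 (not isolated), via lithium cyclobutenolate adduct 4 (not isolated)
Conditions: n-BuLi, THF, −78 °C; add to 2, THF, −78 °C; MeOTf, −78 → 0 °C
Reagents that add atoms: methyl trifluoromethanesulfonate, COS(=O)(=O)C(F)(F)F
Why: Bromine–lithium exchange and 1,2-addition of the aryllithium to one of the two equivalent squarate carbonyl groups is the standard entry to 4-aryl-4-oxycyclobutenones, and trapping the tertiary alkoxide with MeOTf fixes the future C1 oxygen of fragment A as its methyl ether (the new stereocentre is racemic and disappears in step 3).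

Step 2
Reactants: 5 4-methoxy-2,3-di(propan-2-yloxy)-4-(2,4,5-trimethoxyphenyl)cyclobut-2-en-1-one
Product: 8 3-ethyl-4-methoxy-2-(propan-2-yloxy)-4-(2,4,5-trimethoxyphenyl)cyclobut-2-en-1-one (racemic), via tertiary lithium alkoxide 6 (not isolated), via allylic trifluoroacetate 7 (not isolated)
Conditions: EtLi, THF, −78 °C; (CF3CO)2O, −78 °C; H2O, → rt
Reagents that add atoms: ethyllithium, [Li]CC; water, O
Why: 1,2-Addition of EtLi to the remaining carbonyl group and ionisation of the derived trifluoroacetate give an alkoxy-stabilised cyclobutenyl cation that water captures at the distal isopropoxy carbon, so loss of propan-2-ol transposes the enone (squarate addition–transposition sequence) and places ethyl next to the aryl-bearing carbon, as fragment A requires.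

Step 3
Reactants: 8 3-ethyl-4-methoxy-2-(propan-2-yloxy)-4-(2,4,5-trimethoxyphenyl)cyclobut-2-en-1-one
Product: 11 2-ethyl-1,4,5,6,8-pentamethoxy-3-(propan-2-yloxy)naphthalene, via vinylketene 9 (not isolated), via tetramethoxynaphthol 10 (not isolated)
Conditions: p-xylene (degassed), 138 °C; evaporate; NaH, MeI, DMF, 0 °C → rt
Reagents that add atoms: iodomethane, CI
Why: Thermal cyclobutenone ring expansion, in which conrotatory 4π opening turns methoxy outward and aryl inward, the vinylketene closes by 6π electrocyclisation onto the only free ortho position and tautomerises to the naphthol, and this air-sensitive naphthol is methylated at once (Williamson ether synthesis).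

Step 4
Reactants: 11 2-ethyl-1,4,5,6,8-pentamethoxy-3-(propan-2-yloxy)naphthalene
Product: 12 3-ethyl-1,4,5,7,8-pentamethoxynaphthalen-2-ol (ArA–OH)
Conditions: BCl3, CH2Cl2, −78 → −10 °C; H2O
Reagents that add atoms: none
Why: Lewis-acid dealkylation with BCl3 cleaves secondary alkyl aryl ethers by an ionising pathway at temperatures where aryl methyl ethers without a chelating carbonyl neighbour persist, so only the C3 oxygen of fragment A is freed.

Step 5
Reactants: 13 1-chlorobutan-2-one; 14 vinylmagnesium bromide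
Product: 16 2-ethyl-2-vinyloxirane (racemic), via chlorohydrin 15 (not isolated)
Conditions: THF, −78 → 0 °C; aq. NH4Cl; crude 15, aq. NaOH, Et2O, rt; distil
Reagents that add atoms: none
Why: Grignard 1,2-addition to the α-chloroketone is faster than chloride displacement at low temperature, and hydroxide then closes the chlorohydrin by intramolecular Williamson displacement, as in the preparation of isoprene monoepoxide; the racemate is what step 6 needs.

Step 6
Reactants: 12 3-ethyl-1,4,5,7,8-pentamethoxynaphthalen-2-ol; 16 2-ethyl-2-vinyloxirane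
Product: 17 (2R)-2-(ArA-oxy)-2-ethylbut-3-en-1-ol
Conditions: Pd2(dba)3·CHCl3 (2.5 mol %), (S,S)-DACH-phenyl ligand [(1S,2S)-N,N'-bis(2-diphenylphosphinobenzoyl)cyclohexane-1,2-diamine, 7.5 mol %], Et3B (5 mol %), CH2Cl2, rt, slow addition of 16
Reagents that add atoms: none
Why: Tsuji–Trost-type dynamic kinetic asymmetric allylic etherification, in which zerovalent palladium opens both enantiomers of 16 to π-allyl alkoxide zwitterions that interconvert through the σ-complex at the CH2 terminus, the alkoxide (relayed by boron) takes the naphthol proton and delivers the naphthoxide to the neighbouring tertiary terminus, and the chiral pocket of the ligand sets C3 as R.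

Step 7
Reactants: 17 (2R)-2-(ArA-oxy)-2-ethylbut-3-en-1-ol
Product: 18 (2R)-2-(ArA-oxy)-2-ethylbut-3-enal
Conditions: Dess–Martin periodinane, CH2Cl2, 0 °C → rt
Reagents that add atoms: none
Why: Dess–Martin oxidation stops at the aldehyde, which has no α-hydrogen and therefore can neither epimerise nor move its alkene into conjugation.

Step 8
Reactants: 19 o-vanillin (2-hydroxy-3-methoxybenzaldehyde)
Product: 20 5-bromo-2-hydroxy-3-methoxybenzaldehyde
Conditions: Br2, NaOAc, AcOH, rt
Reagents that add atoms: bromine, BrBr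
Why: Electrophilic aromatic bromination is directed para to the free phenol, the established outcome for o-vanillin.

Step 9
Reactants: 20 5-bromo-2-hydroxy-3-methoxybenzaldehyde
Product: 21 2-hydroxy-3,5-dimethoxybenzaldehyde
Conditions: NaOMe, CuBr (10 mol %), MeOH/DMF, 110 °C; aq. HCl
Reagents that add atoms: sodium methoxide, [Na+].[O-]C
Why: Ullmann-type copper-catalysed methoxylation of an aryl bromide, the transformation that turns 5-bromovanillin into syringaldehyde, with the phenoxide formed in the flask shielding the aldehyde from methoxide.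

Step 10
Reactants: 21 2-hydroxy-3,5-dimethoxybenzaldehyde
Product: 22 2,3,5-trimethoxybenzaldehyde
Conditions: MeI, K2CO3, DMF, rt
Reagents that add atoms: iodomethane, CI
Why: Williamson methylation of an acidic salicylaldehyde phenol.

Step 11
Reactants: 22 2,3,5-trimethoxybenzaldehyde
Product: 23 2-bromo-3,5,6-trimethoxybenzaldehyde
Conditions: NBS, MeCN, 0 °C → rt
Reagents that add atoms: N-bromosuccinimide, O=C1CCC(=O)N1Br
Why: Electrophilic aromatic bromination goes to the position para to one methoxy and ortho to another, next to the formyl group, and not to the position squeezed between two methoxy groups, as in the bromination of 3,5-dimethoxybenzaldehyde.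

Step 12
Reactants: 23 2-bromo-3,5,6-trimethoxybenzaldehyde
Product: 24 2-bromo-3-ethenyl-1,4,5-trimethoxybenzene
Conditions: Ph3PCH3Br, KOt-Bu, THF, 0 °C → rt
Reagents that add atoms: methyltriphenylphosphonium bromide, C[P+](c1ccccc1)(c1ccccc1)c1ccccc1.[Br-]
Why: Wittig methylenation of a non-enolisable aromatic aldehyde, to which the aryl bromide is inert.

Step 13
Reactants: 24 2-bromo-3-ethenyl-1,4,5-trimethoxybenzene; 18 (2R)-2-(ArA-oxy)-2-ethylbut-3-enal
Product: 26 (2R)-2-(ArA-oxy)-2-ethyl-1-(2-ethenyl-3,4,6-trimethoxyphenyl)but-3-en-1-ol (both C1 epimers), via vinylaryllithium 25 (not isolated)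
Conditions: n-BuLi, THF, −78 °C; 18, −78 → −20 °C; H2O
Reagents that add atoms: none
Why: Bromine–lithium exchange on o-bromostyrenes is faster at −78 °C than carbolithiation of the vinyl group, and the aryllithium adds 1,2 to the non-enolisable aldehyde to form C4–C4a, giving a carbinol centre as an epimer mixture that step 14 removes.

Step 14
Reactants: 26 (2R)-2-(ArA-oxy)-2-ethyl-1-(2-ethenyl-3,4,6-trimethoxyphenyl)but-3-en-1-ol
Product: 27 (2R)-2-(ArA-oxy)-2-ethyl-1-(2-ethenyl-3,4,6-trimethoxyphenyl)but-3-en-1-one
Conditions: Dess–Martin periodinane, CH2Cl2, rt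
Reagents that add atoms: none
Why: Dess–Martin oxidation of the benzylic alcohol removes the carbinol stereocentre and gives the aryl ketone without touching either vinyl group or the methyl ethers.

Step 15
Reactants: 27 (2R)-2-(ArA-oxy)-2-ethyl-1-(2-ethenyl-3,4,6-trimethoxyphenyl)but-3-en-1-one
Product: 28 (2R)-2-(ArA-oxy)-2-ethyl-5,6,8-trimethoxynaphthalen-1(2H)-one
Conditions: second-generation Grubbs catalyst (H2IMes)(PCy3)Cl2Ru=CHPh (5–10 mol %), CH2Cl2 (0.005 M), 40 °C, argon sparge
Reagents that add atoms: none
Why: After phosphine loss the ruthenium benzylidene exchanges with one terminal alkene of 27, the new alkylidene adds to the other alkene in a [2+2] step, and cycloreversion of the ruthenacyclobutane releases the C1=C2 bond while ethene leaves the flask and drives the equilibrium. The closest known reaction is ring-closing metathesis of o-vinylaryl dienes such as 1-(2-vinylaryl)but-3-en-1-ones to benzo-fused cyclohexenes and naphthalenones. One ring closes, the six-membered carbocycle C1–C2–C3–C4–C4a–C8a, by joining the two vinyl CH carbons, and the ring size enforces the cis alkene. No stereocentre is formed, and C3, which is quaternary and has no acidic hydrogen, keeps its R configuration. The step needs cyclisation to outrun dimerisation and the thermal [3,3] shift of the tertiary allyl naphthyl ether: the fully substituted C3 and the ortho arrangement on the arene hold the alkenes within bonding distance, high dilution suppresses cross metathesis, and 40 °C should stay below the temperature such ethers need to rearrange. Because C3 carries no hydrogen the product cannot tautomerise to a naphthol, so the alkene stays exactly where the dione is wanted.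

Step 16
Reactants: 28 (2R)-2-(ArA-oxy)-2-ethyl-5,6,8-trimethoxynaphthalen-1(2H)-one
Product: 29 (2R,3S,4S)-2-(ArA-oxy)-2-ethyl-3,4-dihydroxy-5,6,8-trimethoxy-3,4-dihydronaphthalen-1(2H)-one
Conditions: OsO4 (5 mol %), NMO, acetone/H2O, rt
Reagents that add atoms: N-methylmorpholine N-oxide, C[N+]1([O-])CCOCC1; water, O
Why: Upjohn dihydroxylation, in which OsO4 adds suprafacially to the only non-aromatic alkene, expected on the face anti to the bulky aryloxy group on C3, to give a cis-diol whose two new stereocentres are erased in step 17, so the other facial isomer converges as well.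

Step 17
Reactants: 29 (2R,3S,4S)-2-(ArA-oxy)-2-ethyl-3,4-dihydroxy-5,6,8-trimethoxy-3,4-dihydronaphthalen-1(2H)-one
Product: 30 (3S)-3-(ArA-oxy)-3-ethyl-5,7,8-trimethoxynaphthalene-1,2,4(3H)-trione
Conditions: IBX, DMSO, rt
Reagents that add atoms: none
Why: IBX oxidation converts 1,2-diols into 1,2-diketones without C–C cleavage under neutral conditions that spare the aryl methyl ethers and avoid retro-aldol opening at C2–C3.

Step 18
Reactants: 30 (3S)-3-(ArA-oxy)-3-ethyl-5,7,8-trimethoxynaphthalene-1,2,4(3H)-trione
Product: 31 (3S)-3-ethyl-3-[(3-ethyl-5,7,8-trimethoxy-1,4-dioxo-1,4-dihydronaphthalen-2-yl)oxy]-5,7,8-trimethoxynaphthalene-1,2,4(3H)-trione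
Conditions: (NH4)2Ce(NO3)6, MeCN/H2O, 0 °C
Reagents that add atoms: water, O
Why: Oxidative demethylation of a 1,4-dimethoxyarene by tetravalent cerium takes place on the hexaoxygenated naphthalene, by far the most easily oxidised arene now that the fragment B arene carries two acyl groups, and oxidation of either naphthalene ring leads to the same final product because the naphthazarin tautomers equilibrate after step 19.

Step 19
Reactants: 31 (3S)-3-ethyl-3-[(3-ethyl-5,7,8-trimethoxy-1,4-dioxo-1,4-dihydronaphthalen-2-yl)oxy]-5,7,8-trimethoxynaphthalene-1,2,4(3H)-trione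
Product: 32 (3S)-3-ethyl-3-[(3-ethyl-5,7,8-trihydroxy-1,4-dioxo-1,4-dihydronaphthalen-2-yl)oxy]-5,7,8-trihydroxynaphthalene-1,2,4(3H)-trione (target)
Conditions: BBr3 (excess), CH2Cl2, −78 → 0 °C; H2O
Reagents that add atoms: none
Why: Lewis-acid ether cleavage with BBr3 lets bromide attack the six methyl groups (four of them activated by chelation to peri carbonyl groups), whereas the C3–O bond sits on a quaternary carbon flanked by two carbonyl groups and can neither ionise nor undergo backside displacement.

**Compound list**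

1 | 1-bromo-2,4,5-trimethoxybenzene | COc1cc(OC)c(OC)cc1Br | starting material
2 | diisopropyl squarate | CC(C)OC1=C(OC(C)C)C(=O)C1=O | starting material
3 | 2,4,5-trimethoxyphenyllithium | [Li]c1cc(OC)c(OC)cc1OC | intermediate
4 | lithium 4-oxo-2,3-di(propan-2-yloxy)-1-(2,4,5-trimethoxyphenyl)cyclobut-2-en-1-olate (racemic) | [Li+].[O-]C1(c2cc(OC)c(OC)cc2OC)C(=O)C(OC(C)C)=C1OC(C)C | intermediate
5 | 4-methoxy-2,3-di(propan-2-yloxy)-4-(2,4,5-trimethoxyphenyl)cyclobut-2-en-1-one (racemic) | COC1(c2cc(OC)c(OC)cc2OC)C(=O)C(OC(C)C)=C1OC(C)C | intermediate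
6 | lithium 1-ethyl-4-methoxy-2,3-di(propan-2-yloxy)-4-(2,4,5-trimethoxyphenyl)cyclobut-2-en-1-olate (racemic, diastereomer mixture) | [Li+].[O-]C1(CC)C(OC(C)C)=C(OC(C)C)C1(OC)c1cc(OC)c(OC)cc1OC | intermediate
7 | 1-ethyl-4-methoxy-2,3-di(propan-2-yloxy)-4-(2,4,5-trimethoxyphenyl)cyclobut-2-en-1-yl trifluoroacetate | CCC1(OC(=O)C(F)(F)F)C(OC(C)C)=C(OC(C)C)C1(OC)c1cc(OC)c(OC)cc1OC | intermediate
8 | 3-ethyl-4-methoxy-2-(propan-2-yloxy)-4-(2,4,5-trimethoxyphenyl)cyclobut-2-en-1-one (racemic) | CCC1=C(OC(C)C)C(=O)C1(OC)c1cc(OC)c(OC)cc1OC | intermediate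
9 | (3E)-3-ethyl-4-methoxy-2-(propan-2-yloxy)-4-(2,4,5-trimethoxyphenyl)buta-1,3-dien-1-one | O=C=C(OC(C)C)/C(CC)=C(/OC)c1cc(OC)c(OC)cc1OC | intermediate
10 | 3-ethyl-4,5,7,8-tetramethoxy-2-(propan-2-yloxy)naphthalen-1-ol | CCc1c(OC(C)C)c(O)c2c(OC)c(OC)cc(OC)c2c1OC | intermediate
11 | 2-ethyl-1,4,5,6,8-pentamethoxy-3-(propan-2-yloxy)naphthalene | CCc1c(OC(C)C)c(OC)c2c(OC)c(OC)cc(OC)c2c1OC | intermediate
12 | 3-ethyl-1,4,5,7,8-pentamethoxynaphthalen-2-ol | CCc1c(O)c(OC)c2c(OC)c(OC)cc(OC)c2c1OC | intermediate
13 | 1-chlorobutan-2-one | CCC(=O)CCl | starting material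
14 | vinylmagnesium bromide | C=C[Mg]Br | starting material
15 | 3-(chloromethyl)pent-1-en-3-ol (racemic) | CCC(O)(CCl)C=C | intermediate
16 | 2-ethyl-2-vinyloxirane (racemic) | CCC1(C=C)CO1 | intermediate
17 | (2R)-2-(ArA-oxy)-2-ethylbut-3-en-1-ol | COc1c(O[C@](CO)(CC)C=C)c(CC)c(OC)c2c(OC)cc(OC)c(OC)c12 | intermediate
18 | (2R)-2-(ArA-oxy)-2-ethylbut-3-enal | COc1c(O[C@](C=O)(CC)C=C)c(CC)c(OC)c2c(OC)cc(OC)c(OC)c12 | intermediate
19 | o-vanillin | COc1cccc(C=O)c1O | starting material
20 | 5-bromo-2-hydroxy-3-methoxybenzaldehyde | COc1cc(Br)cc(C=O)c1O | intermediate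
21 | 2-hydroxy-3,5-dimethoxybenzaldehyde | COc1cc(OC)c(O)c(C=O)c1 | intermediate
22 | 2,3,5-trimethoxybenzaldehyde | COc1cc(OC)c(OC)c(C=O)c1 | intermediate
23 | 2-bromo-3,5,6-trimethoxybenzaldehyde | COc1cc(OC)c(OC)c(C=O)c1Br | intermediate
24 | 2-bromo-3-ethenyl-1,4,5-trimethoxybenzene | COc1cc(OC)c(OC)c(C=C)c1Br | intermediate
25 | (2-ethenyl-3,4,6-trimethoxyphenyl)lithium | [Li]c1c(OC)cc(OC)c(OC)c1C=C | intermediate
26 | (2R)-2-(ArA-oxy)-2-ethyl-1-(2-ethenyl-3,4,6-trimethoxyphenyl)but-3-en-1-ol (C1 epimers) | COc1c(O[C@](C(O)c3c(OC)cc(OC)c(OC)c3C=C)(CC)C=C)c(CC)c(OC)c2c(OC)cc(OC)c(OC)c12 | intermediate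
27 | (2R)-2-(ArA-oxy)-2-ethyl-1-(2-ethenyl-3,4,6-trimethoxyphenyl)but-3-en-1-one | COc1c(O[C@](C(=O)c3c(OC)cc(OC)c(OC)c3C=C)(CC)C=C)c(CC)c(OC)c2c(OC)cc(OC)c(OC)c12 | intermediate
28 | (2R)-2-(ArA-oxy)-2-ethyl-5,6,8-trimethoxynaphthalen-1(2H)-one | COc1c(O[C@]3(CC)C=Cc4c(OC)c(OC)cc(OC)c4C3=O)c(CC)c(OC)c2c(OC)cc(OC)c(OC)c12 | intermediate
29 | (2R,3S,4S)-2-(ArA-oxy)-2-ethyl-3,4-dihydroxy-5,6,8-trimethoxy-3,4-dihydronaphthalen-1(2H)-one | COc1c(O[C@]3(CC)[C@@H](O)[C@@H](O)c4c(OC)c(OC)cc(OC)c4C3=O)c(CC)c(OC)c2c(OC)cc(OC)c(OC)c12 | intermediate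
30 | (3S)-3-(ArA-oxy)-3-ethyl-5,7,8-trimethoxynaphthalene-1,2,4(3H)-trione | COc1c(O[C@]3(CC)C(=O)C(=O)c4c(OC)c(OC)cc(OC)c4C3=O)c(CC)c(OC)c2c(OC)cc(OC)c(OC)c12 | intermediate
31 | (3S)-3-ethyl-3-[(3-ethyl-5,7,8-trimethoxy-1,4-dioxo-1,4-dihydronaphthalen-2-yl)oxy]-5,7,8-trimethoxynaphthalene-1,2,4(3H)-trione | CCC1=C(O[C@]2(CC)C(=O)C(=O)c3c(OC)c(OC)cc(OC)c3C2=O)C(=O)c2c(OC)c(OC)cc(OC)c2C1=O | intermediate
32 | (3S)-3-ethyl-3-[(3-ethyl-5,7,8-trihydroxy-1,4-dioxo-1,4-dihydronaphthalen-2-yl)oxy]-5,7,8-trihydroxynaphthalene-1,2,4(3H)-trione | CCC1=C(O[C@]2(CC)C(=O)C(=O)c3c(O)c(O)cc(O)c3C2=O)C(=O)c2c(O)c(O)cc(O)c2C1=O | target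

**Step count**

Total step count: 19. Longest linear sequence: 13 steps (1–4, 6, 7, 13–19).

**Steps most likely to fail**

Step 6. The naphthol is flanked by methoxy and ethyl groups and must attack a fully substituted allyl terminus.
- What may go wrong: attack at the unsubstituted CH2 terminus, slow capture that leaves the epoxide to oligomerise or isomerise, weak enantioface discrimination, or re-ionisation of the tertiary allyl ether with loss of regio- and enantiopurity.
- Fallback: it sets out from 12, returns at 17, and makes the C–O bond before the carbon becomes quaternary.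
- Rh2(OAc)4-catalysed O–H insertion of diethyl diazomalonate into 12 should give diethyl 2-(ArA-oxy)malonate F1.
- C-Ethylation (NaH, EtI, DMF) gives diethyl 2-(ArA-oxy)-2-ethylmalonate F2.
- LiAlH4 reduces both esters to the prochiral 2-(ArA-oxy)-2-ethylpropane-1,3-diol F3.
- Lipase-catalysed monoacetylation with vinyl acetate differentiates the enantiotopic arms and gives (2R)-2-(ArA-oxy)-2-(hydroxymethyl)butyl acetate F4.
- Dess–Martin oxidation gives (2S)-2-(ArA-oxy)-2-formylbutyl acetate F5.
- Wittig methylenation gives (2R)-2-(ArA-oxy)-2-ethylbut-3-en-1-yl acetate F6.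
- K2CO3 in MeOH removes the acetate to reach 17.

Step 15. Both alkenes are hindered: one sits on a quaternary carbon and the other lies between two ortho substituents. The ring to be formed must also bring the C4 carbonyl group towards the plane of an arene that carries a peri methoxy group.
- What may go wrong: slow initiation, catalyst decay, intermolecular metathesis, or alkene migration by ruthenium hydrides.
- Fallback: it sets out from 26, returns at 28, and closes the ring one oxidation level lower, where C4 is tetrahedral and that planarity is not demanded.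
- Treating the epimeric carbinols 26 with (H2IMes)(PCy3)Cl2Ru=CHPh in dilute CH2Cl2 should give (2R)-2-(ArA-oxy)-2-ethyl-5,6,8-trimethoxy-1,2-dihydronaphthalen-1-ol F7.
- Dess–Martin oxidation then gives 28.

Step 19. Six ethers must fall in a molecule that holds a vicinal tricarbonyl array and an inter-fragment oxygen that has become a vinylogous ester.
- What may go wrong: loss of the fragment link by conjugate addition of bromide to the quinone and expulsion of the C3 alkoxide, incomplete cleavage of the two non-chelated methoxy groups, or Lewis-acid degradation of the trione.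
- Fallback: it sets out from 30, ends at 32, and demethylates while the link is still a plain aryl ether, with air replacing the cerium oxidant.
- Excess BBr3 on 30 cleaves all eight methyl ethers to (3S)-3-ethyl-3-[(3-ethyl-1,4,5,7,8-pentahydroxynaphthalen-2-yl)oxy]-5,7,8-trihydroxynaphthalene-1,2,4(3H)-trione F8.
- This leuco-naphthazarin should be oxidised by air during a neutral to weakly acidic work-up to give 32.

Further compounds
F1 | step 6 | diethyl 2-(ArA-oxy)malonate | CCOC(=O)C(Oc1c(CC)c(OC)c2c(OC)cc(OC)c(OC)c2c1OC)C(=O)OCC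
F2 | step 6 | diethyl 2-(ArA-oxy)-2-ethylmalonate | CCOC(=O)C(CC)(Oc1c(CC)c(OC)c2c(OC)cc(OC)c(OC)c2c1OC)C(=O)OCC
F3 | step 6 | 2-(ArA-oxy)-2-ethylpropane-1,3-diol | CCC(CO)(CO)Oc1c(CC)c(OC)c2c(OC)cc(OC)c(OC)c2c1OC
F4 | step 6 | (2R)-2-(ArA-oxy)-2-(hydroxymethyl)butyl acetate | COc1c(O[C@](COC(C)=O)(CC)CO)c(CC)c(OC)c2c(OC)cc(OC)c(OC)c12
F5 | step 6 | (2S)-2-(ArA-oxy)-2-formylbutyl acetate | COc1c(O[C@](COC(C)=O)(CC)C=O)c(CC)c(OC)c2c(OC)cc(OC)c(OC)c12
F6 | step 6 | (2R)-2-(ArA-oxy)-2-ethylbut-3-en-1-yl acetate | COc1c(O[C@](COC(C)=O)(CC)C=C)c(CC)c(OC)c2c(OC)cc(OC)c(OC)c12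
F7 | step 15 | (2R)-2-(ArA-oxy)-2-ethyl-5,6,8-trimethoxy-1,2-dihydronaphthalen-1-ol (C1 epimers) | COc1c(O[C@]3(CC)C=Cc4c(OC)c(OC)cc(OC)c4C3O)c(CC)c(OC)c2c(OC)cc(OC)c(OC)c12
F8 | step 19 | (3S)-3-ethyl-3-[(3-ethyl-1,4,5,7,8-pentahydroxynaphthalen-2-yl)oxy]-5,7,8-trihydroxynaphthalene-1,2,4(3H)-trione | CCc1c(O[C@]2(CC)C(=O)C(=O)c3c(O)c(O)cc(O)c3C2=O)c(O)c2c(O)c(O)cc(O)c2c1O
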